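**Remark (assumption):** The target has no stereocentre, stereoaxis or configurable double bond, and its SMILES carries no descriptor. The request for a single enantiomer is therefore met by the constitution alone. The sp3 centres in 8, 9 and 11 are racemic and are erased in step 5. Compounds 1, 4 and 6 are taken to be catalogue chemicals.

## Structural features

1. The target is a flat, achiral flavonol. Benzo ring A (C4a, C5–C8, C8a) is fused along C4a–C8a to γ-pyrone ring C (O1, C2, C3, C4), which carries the 4-hydroxyphenyl ring B through the C2–C1' bond.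
2. No stereocentres stand anywhere, so nothing needs stereochemical control.
3. Ring A is hexasubstituted: five contiguous carbons (C5, C6, C7, C8, C8a) bear oxygen, the sixth (C4a) bears the C4 carbonyl, and no ring-A C–H remains for late functionalisation.
4. Of the four exocyclic oxygens on ring A only C5–OH, hydrogen-bonded to C4=O, is free, so three methyl ethers must be placed next to one phenol.
5. The fragile groups are the C3–OH/C4=O diosphenol (oxidation, base-induced opening of ring C), the very electron-rich ring A (oxidation toward a 5,8-quinone), and the methyl ether at C6 next to C5–OH (Lewis acids).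
6. The real difficulty is therefore not ring C, which every standard flavonol synthesis closes, but the regiodefined penta-oxygenated ring A.
7. The key step exploits three facts. C5–O and C8–O are para. C6 and C7 between them carry identical methoxy groups. The remaining edge C4a=C8a is also the C5=C6 enol-ether bond of a monocyclic γ-pyrone. C5–C6–C7–C8 is thus a latent squarate C4 unit.
8. In one sentence: ring A is grown onto a finished B–C unit by thermal ring expansion of a 4-(γ-pyron-2-yl)-2,3,4-trimethoxycyclobutenone, instead of being brought in as an arene.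

## Logic of the disconnections

**13 ⇒ 12.** The two O–CH2 acetal bonds on O3 and O4' are cut. Both acidic hydroxyls would quench the carbanion and capture the ketene used earlier, so they must be masked. There is no skeletal gain. The forward step must unmask them without touching the three aryl methyl ethers or C5–OH.

**12 ⇒ 9 (key).** C4a–C5 of ring A is cut, and in the retrosynthetic sense C5 is re-bonded to C8, so that C5–C6–C7–C8 contracts to a four-membered ring hanging from C8a.
- Reason: this is the only cut that removes the hexasubstituted benzene itself and also explains why exactly C5 carries the free OH.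
- Gain: 12, with its fully substituted arene, becomes 9, an sp3-linked pair of two simple rings and an isomer of 12.
- Demand: the four-membered ring must open with the pyrone rotating toward the ketene, closure onto the pyrone C=C must outrun intermolecular ketene loss, and the C8 oxygen must already be methylated.

**9 ⇒ 5 + 6.** C8–C8a and the O–CH3 bond on the C8 oxygen are cut. The cut is convergent, and 6 is symmetrical, so it poses no regiochemical question on its side. The molecule falls into a B–C unit and a commercial C4 ring. The forward step needs a carbanion at the pyrone carbon next to O1 and not at the one next to C4=O. It also needs a single 1,2-addition and trapping of the alkoxide on oxygen.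

**5 ⇒ 3 + 4.** C2–C1' is cut. This is the only bond between ring B and ring C, and C2 of a 3-oxy-γ-pyrone is easily halogenated. Ring B becomes a commercial boronic acid. The forward coupling must proceed at a vinylogous acyl halide without hydrolysing it.

**3 ⇒ 2.** The O3–CH2 acetal bond is cut. The enol must be masked before Pd and amide-base chemistry. The gain is tactical only. The forward step needs O-alkylation rather than C-alkylation.

**2 ⇒ 1.** C2–I is cut. The 3-OH activates precisely C2, which leads back to a commercial C5 heterocycle. The forward step needs mono-iodination at C2 only.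

## Other disconnections considered

**Alternative 1:** This is the first that comes to mind.
- Cut: O1–C2 and C3–OH in ring C, then C2–C3.
- Forward: Claisen–Schmidt condensation of 1-[2-(benzyloxy)-6-hydroxy-3,4,5-trimethoxyphenyl]ethan-1-one A1 with 4-(benzyloxy)benzaldehyde A2 gives the chalcone A3. Algar–Flynn–Oyamada oxidative cyclisation with alkaline peroxide and debenzylation follow.
- Grounds for rejection: the cut closes the easy ring and passes the whole difficulty on to A1. A1 is itself a hexasubstituted benzene that needs several serial oxygenations and protections of a simpler phenol. In addition, the 6'-alkoxy group of A3 twists the enone out of plane and is expected to favour phenoxide attack at the α-carbon (5-exo). That diverts the key step toward the aurone manifold. The chosen plan builds the arene and places its single OH in one isomerisation.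

**Alternative 2:**
- Cut: C4–C4a, C3–C4 and O1–C2.
- Forward: a three-component Pd-catalysed carbonylative Sonogashira coupling and 6-endo cyclisation of 3-(benzyloxy)-2-iodo-4,5,6-trimethoxyphenol A4 with 1-(benzyloxy)-4-ethynylbenzene A5 gives the flavone A6. C3 is then hydroxylated by lithiation/borylation/oxidation, and the benzyl groups are removed.
- Grounds for rejection: the idea is attractive as a multicomponent step, but A4 is again a hexasubstituted arene and no easier than A1. Its C–I bond is flanked by two ortho oxygens, so oxidative addition and CO insertion should be slow. 5-exo closure competes with 6-endo closure, and the C3 oxygen needs an extra redox step. Ring A stays unsolved and the route is longer.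

**Alternative 3:**
- Cut: C6–O and C8–O, by late oxygenation of an intact flavonol.
- Forward: kaempferol A7 is selectively protected and 7-O-methylated, then dibrominated to 3-(benzyloxy)-2-[4-(benzyloxy)phenyl]-6,8-dibromo-5-hydroxy-7-methoxy-4H-chromen-4-one A8. A double Ullmann-type copper-mediated methoxylation and debenzylation follow.
- Grounds for rejection: the four hydroxyls of A7 must be told apart in three different ways. Both C–Br bonds of A8 are di-ortho-substituted, so reduction of C–Br can compete with C–O coupling. Every step is a functional-group change on the full skeleton and brings no gain in simplicity. The chosen plan needs no selective alkylation or dealkylation on ring A.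

Key step: step 5

## Route

Step 1
Reactants: 1 3-hydroxy-4H-pyran-4-one (pyromeconic acid)
Product: 2 3-hydroxy-2-iodo-4H-pyran-4-one
Conditions: NIS (1.05 equiv), MeCN, 0 °C → rt, dark
Reagents that add atoms: N-iodosuccinimide, O=C1CCC(=O)N1I
Why: Electrophilic iodination of an enol: the 3-OH makes C2 the nucleophilic enol β-carbon, the site at which 3-hydroxy-4-pyranones also undergo bromination, Mannich and aldol reactions, whereas C5 lacks this activation and C6 is electrophilic.

Step 2
Reactants: 2 3-hydroxy-2-iodo-4H-pyran-4-one
Product: 3 2-iodo-3-(methoxymethoxy)-4H-pyran-4-one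
Conditions: MOMCl, K2CO3, acetone, 0 °C → rt
Reagents that add atoms: chloromethyl methyl ether, COCCl
Why: Williamson-type O-alkylation of an acidic enol by a hard oxocarbenium-like electrophile, which favours O over C; the MOM acetal is inert to Pd/phosphate, hindered lithium amides, cold MeOTf and neutral heating, and is removed by mild acid.

Step 3
Reactants: 3 2-iodo-3-(methoxymethoxy)-4H-pyran-4-one; 4 [4-(methoxymethoxy)phenyl]boronic acid
Product: 5 3-(methoxymethoxy)-2-[4-(methoxymethoxy)phenyl]-4H-pyran-4-one
Conditions: Pd(dppf)Cl2 (3 mol %), K3PO4, 1,4-dioxane/H2O 10:1, 70 °C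
Reagents that add atoms: none
Why: Suzuki–Miyaura coupling: the C2–I bond is a vinylogous acyl iodide and should undergo fast oxidative addition, so a mild phosphate base and moderate temperature suffice and the pyrone ring and both acetals are spared.

Step 4
Reactants: 5 3-(methoxymethoxy)-2-[4-(methoxymethoxy)phenyl]-4H-pyran-4-one; 6 3,4-dimethoxycyclobut-3-ene-1,2-dione (dimethyl squarate)
Product: 9 2,3,4-trimethoxy-4-{5-(methoxymethoxy)-6-[4-(methoxymethoxy)phenyl]-4-oxo-4H-pyran-2-yl}cyclobut-2-en-1-one (racemic), via 6-lithio-γ-pyrone 7 (not isolated), via lithium cyclobutenolate 8 (not isolated)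
Conditions: LiTMP (TMPH, n-BuLi), THF, −78 °C; cannulated into 6, THF, −78 °C; MeOTf (1.1 equiv), −78 → −20 °C
Reagents that add atoms: methyl trifluoromethanesulfonate, COS(=O)(=O)C(F)(F)F
Why: Deprotonative lithiation at the C–H next to the ring oxygen (the site at which chromones and 4-pyridones are lithiated and γ-pyrones exchange hydrogen under base, owing to the inductive effect of O1 and pyrylium-olate stabilisation), then 1,2-addition of the organolithium to a squarate ester carbonyl and in situ O-methylation of the tertiary alkoxide, both standard operations of cyclobutenedione chemistry. The hindered amine does not add to 6, inverse addition prevents double addition, and the alkoxide should outcompete the pyrone carbonyl oxygen for one equivalent of MeOTf in the cold. The new quaternary centre forms as a racemate and is destroyed in step 5.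

Step 5
Reactants: 9 2,3,4-trimethoxy-4-{5-(methoxymethoxy)-6-[4-(methoxymethoxy)phenyl]-4-oxo-4H-pyran-2-yl}cyclobut-2-en-1-one
Product: 12 5-hydroxy-6,7,8-trimethoxy-3-(methoxymethoxy)-2-[4-(methoxymethoxy)phenyl]-4H-chromen-4-one, via (Z)-dienylketene 10 (not isolated), via 4aH-chromene-4,5-dione 11 (not isolated)
Conditions: PhMe (0.01 M), 110 °C, Ar
Reagents that add atoms: none
Why: The step is a Moore-type thermal ring expansion of a 4-alkenyl/heteroaryl-4-alkoxycyclobutenone to a hydroquinone monoether, with a γ-pyron-2-yl group as the unsaturated substituent. Heat breaks the C(=O)–C(sp3) bond of the four-membered ring in a conrotatory 4π electrocyclic opening to dienylketene 10. Torquoselectivity sends the donor OMe on the sp3 carbon outward and the π-acceptor pyronyl group inward, which gives (Z)-10 with the pyrone C5=C6 bond (numbering of 5) beside the ketene, and any E-ketene can only re-close to 9, so the step corrects itself. Ring A, a six-membered carbocycle, closes by a thermally allowed disrotatory 6π electrocyclisation that forms C4a–C5 and is polarity-matched, because pyrone C5 is the nucleophilic β-carbon of the O1–C6=C5 enol ether and the ketene carbon is electrophilic. Dienone 11 holds one transient stereocentre (C4a–H), which is lost on enolisation to 12 under the drive of aromatisation and the C5–OH···O=C4 hydrogen bond, so no stereocentre remains. Site selectivity is structural, since the pyrone carbon that bears the C4 unit has only one carbon neighbour (the other is O1) and only one annulation mode exists. The placement of OH against OMe is also structural: the former carbinol carbon, already methylated, is bonded to C8a and becomes C8–OMe, while the former carbonyl carbon becomes C5–OH, so the single free phenol appears at the right place without selective methylation or demethylation. High dilution under argon suppresses intermolecular capture of the ketene, and the MOM acetals are inert in neutral toluene at this temperature.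

Step 6
Reactants: 12 5-hydroxy-6,7,8-trimethoxy-3-(methoxymethoxy)-2-[4-(methoxymethoxy)phenyl]-4H-chromen-4-one
Product: 13 3,5-dihydroxy-2-(4-hydroxyphenyl)-6,7,8-trimethoxy-4H-chromen-4-one (3,5,4'-trihydroxy-6,7,8-trimethoxyflavone)
Conditions: aq. HCl (cat.), MeOH, 50 °C
Reagents that add atoms: none
Why: Acid-catalysed transacetalisation (MOM methanolysis) frees O3 and O4' while aryl methyl ethers are inert to dilute protic acid. Even a Wessely–Moser-type opening and re-closure of ring C would be degenerate here, because C6 and C8 carry the same group.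

## Compound list

1 | 3-hydroxy-4H-pyran-4-one (pyromeconic acid) | O=c1ccocc1O | starting material
2 | 3-hydroxy-2-iodo-4H-pyran-4-one | O=c1ccoc(I)c1O | intermediate
3 | 2-iodo-3-(methoxymethoxy)-4H-pyran-4-one | COCOc1c(I)occc1=O | intermediate
4 | [4-(methoxymethoxy)phenyl]boronic acid | COCOc1ccc(cc1)B(O)O | starting material
5 | 3-(methoxymethoxy)-2-[4-(methoxymethoxy)phenyl]-4H-pyran-4-one | COCOc1ccc(cc1)-c1occc(=O)c1OCOC | intermediate
6 | 3,4-dimethoxycyclobut-3-ene-1,2-dione (dimethyl squarate) | COC1=C(OC)C(=O)C1=O | starting material
7 | 6-lithio-3-(methoxymethoxy)-2-[4-(methoxymethoxy)phenyl]-4H-pyran-4-one (not isolated) | [Li]c1cc(=O)c(OCOC)c(-c2ccc(OCOC)cc2)o1 | intermediate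
8 | lithium 2,3-dimethoxy-1-{5-(methoxymethoxy)-6-[4-(methoxymethoxy)phenyl]-4-oxo-4H-pyran-2-yl}-4-oxocyclobut-2-en-1-olate (racemic, not isolated) | [Li+].[O-]C1(C(OC)=C(OC)C1=O)c1cc(=O)c(OCOC)c(-c2ccc(OCOC)cc2)o1 | intermediate
9 | 2,3,4-trimethoxy-4-{5-(methoxymethoxy)-6-[4-(methoxymethoxy)phenyl]-4-oxo-4H-pyran-2-yl}cyclobut-2-en-1-one (racemic) | COC1=C(OC)C(OC)(c2cc(=O)c(OCOC)c(-c3ccc(OCOC)cc3)o2)C1=O | intermediate
10 | (Z)-2,3,4-trimethoxy-4-{5-(methoxymethoxy)-6-[4-(methoxymethoxy)phenyl]-4-oxo-4H-pyran-2-yl}buta-1,3-dien-1-one (not isolated) | O=C=C(OC)/C(OC)=C(OC)\c1cc(=O)c(OCOC)c(-c2ccc(OCOC)cc2)o1 | intermediate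
11 | 6,7,8-trimethoxy-3-(methoxymethoxy)-2-[4-(methoxymethoxy)phenyl]-4aH-chromene-4,5-dione (racemic, not isolated) | COC1=C(OC)C(=O)C2C(=O)C(OCOC)=C(c3ccc(OCOC)cc3)OC2=C1OC | intermediate
12 | 5-hydroxy-6,7,8-trimethoxy-3-(methoxymethoxy)-2-[4-(methoxymethoxy)phenyl]-4H-chromen-4-one | COCOc1ccc(cc1)-c1oc2c(OC)c(OC)c(OC)c(O)c2c(=O)c1OCOC | intermediate
13 | 3,5-dihydroxy-2-(4-hydroxyphenyl)-6,7,8-trimethoxy-4H-chromen-4-one | COc1c(OC)c(O)c2c(=O)c(O)c(-c3ccc(O)cc3)oc2c1OC | target

## Step count and least certain steps

Total step count: 6. Longest linear sequence: 6 (1 → 2 → 3 → 5 → 9 → 12 → 13). Compounds 4 and 6 enter as purchased.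

**Step 5 (key step).**
- Risk: the 6π closure onto the cross-conjugated pyrone C=C may be slower than onto a plain alkene. The dienylketene could then be consumed between molecules, by acylation of the phenol already formed, by capture of adventitious water, or by dimerisation. Prolonged heating could also erode the acetals.
- Fallback (sets out from 6, comes back at 13): the squarate-to-arene idea is kept, but the ketene closes onto a simple enol ether and ring C is then made classically. 1-Ethoxyvinyllithium is added to 6 at −78 °C and the alkoxide is methylated in situ with MeOTf to give 4-(1-ethoxyethenyl)-2,3,4-trimethoxycyclobut-2-en-1-one F1. Heating in toluene should give 5-ethoxy-2,3,4-trimethoxyphenol F2, whose only free ring position lies between OH and OEt. C-acylation there with methoxyacetic anhydride and BF3·OEt2 gives 1-(2-ethoxy-6-hydroxy-3,4,5-trimethoxyphenyl)-2-methoxyethan-1-one F3. Allan–Robinson condensation with 4-(benzyloxy)benzoic anhydride and its potassium salt gives 2-[4-(benzyloxy)phenyl]-5-ethoxy-3,6,7,8-tetramethoxy-4H-chromen-4-one F4. Hydrogenolysis (H2, Pd/C) gives 5-ethoxy-2-(4-hydroxyphenyl)-3,6,7,8-tetramethoxy-4H-chromen-4-one F5. Chelation-directed dealkylation of the two ethers that flank C4=O (AlBr3, MeCN, 0 °C, short contact) gives 13.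

**Step 4.** Three processes threaten it.
- Carbonyl-directed deprotonation may occur at the pyrone C–H next to C4=O instead of the one next to O1.
- The lithiated pyrone may self-condense by conjugate addition to pyrone that has not yet been metalated.
- MeOTf may methylate the pyrone carbonyl oxygen (pyrylium formation) in competition with the hindered tertiary alkoxide.
- Fallback (sets out from 5 and 6, comes back at 12): the two para oxygens are told apart after ring formation, by chelation, and not before it. Compound 5 is metalated with the softer TMPMgCl·LiCl (−40 °C), added to 6 and quenched with aqueous NH4Cl. This gives 6-(1-hydroxy-2,3-dimethoxy-4-oxocyclobut-2-en-1-yl)-3-(methoxymethoxy)-2-[4-(methoxymethoxy)phenyl]-4H-pyran-4-one F6. Wrong-site metalation would give the isomer 5-(1-hydroxy-2,3-dimethoxy-4-oxocyclobut-2-en-1-yl)-3-(methoxymethoxy)-2-[4-(methoxymethoxy)phenyl]-4H-pyran-4-one F7. Because 6 is symmetrical, both should converge on heating (toluene, argon, dithionite work-up) on the same hydroquinone, 5,8-dihydroxy-6,7-dimethoxy-3-(methoxymethoxy)-2-[4-(methoxymethoxy)phenyl]-4H-chromen-4-one F8, so the site of metalation no longer matters. One equivalent of Me2SO4 with K2CO3 in acetone should then alkylate only the unchelated C8–OH and give 12.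

**Step 3.**
- Risk: C2 of 3 is a vinylogous acyl iodide. Addition–elimination of hydroxide or phosphate at C2, or base-induced opening of the pyrone ring, may compete with transmetalation in the aqueous basic medium. Reduction of the C–I bond is also possible.
- Fallback (sets out from 3, comes back at 5): the polarity of the coupling is reversed, so no base and no water are needed. Zinc dust with LiCl inserts into the C–I bond of 3 (THF, 25 °C) to give iodo[3-(methoxymethoxy)-4-oxo-4H-pyran-2-yl]zinc F9. Negishi coupling of F9 with 1-iodo-4-(methoxymethoxy)benzene (Pd2(dba)3, SPhos, THF, 40 °C) gives 5.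

## Further compounds

F1 | step 5 | 4-(1-ethoxyethenyl)-2,3,4-trimethoxycyclobut-2-en-1-one (racemic) | C=C(OCC)C1(OC)C(OC)=C(OC)C1=O
F2 | step 5 | 5-ethoxy-2,3,4-trimethoxyphenol | CCOc1cc(O)c(OC)c(OC)c1OC
F3 | step 5 | 1-(2-ethoxy-6-hydroxy-3,4,5-trimethoxyphenyl)-2-methoxyethan-1-one | CCOc1c(OC)c(OC)c(OC)c(O)c1C(=O)COC
F4 | step 5 | 2-[4-(benzyloxy)phenyl]-5-ethoxy-3,6,7,8-tetramethoxy-4H-chromen-4-one | CCOc1c(OC)c(OC)c(OC)c2oc(-c3ccc(OCc4ccccc4)cc3)c(OC)c(=O)c12
F5 | step 5 | 5-ethoxy-2-(4-hydroxyphenyl)-3,6,7,8-tetramethoxy-4H-chromen-4-one | CCOc1c(OC)c(OC)c(OC)c2oc(-c3ccc(O)cc3)c(OC)c(=O)c12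
F6 | step 4 | 6-(1-hydroxy-2,3-dimethoxy-4-oxocyclobut-2-en-1-yl)-3-(methoxymethoxy)-2-[4-(methoxymethoxy)phenyl]-4H-pyran-4-one (racemic) | COC1=C(OC)C(O)(c2cc(=O)c(OCOC)c(-c3ccc(OCOC)cc3)o2)C1=O
F7 | step 4 | 5-(1-hydroxy-2,3-dimethoxy-4-oxocyclobut-2-en-1-yl)-3-(methoxymethoxy)-2-[4-(methoxymethoxy)phenyl]-4H-pyran-4-one (racemic) | COC1=C(OC)C(O)(c2coc(-c3ccc(OCOC)cc3)c(OCOC)c2=O)C1=O
F8 | step 4 | 5,8-dihydroxy-6,7-dimethoxy-3-(methoxymethoxy)-2-[4-(methoxymethoxy)phenyl]-4H-chromen-4-one | COCOc1ccc(cc1)-c1oc2c(O)c(OC)c(OC)c(O)c2c(=O)c1OCOC
F9 | step 3 | iodo[3-(methoxymethoxy)-4-oxo-4H-pyran-2-yl]zinc | I[Zn]c1occc(=O)c1OCOC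
A1 | alternative 1 | 1-[2-(benzyloxy)-6-hydroxy-3,4,5-trimethoxyphenyl]ethan-1-one | CC(=O)c1c(O)c(OC)c(OC)c(OC)c1OCc1ccccc1
A2 | alternative 1 | 4-(benzyloxy)benzaldehyde | O=Cc1ccc(OCc2ccccc2)cc1
A3 | alternative 1 | (E)-1-[2-(benzyloxy)-6-hydroxy-3,4,5-trimethoxyphenyl]-3-[4-(benzyloxy)phenyl]prop-2-en-1-one | O=C(/C=C/c1ccc(OCc2ccccc2)cc1)c1c(O)c(OC)c(OC)c(OC)c1OCc1ccccc1
A4 | alternative 2 | 3-(benzyloxy)-2-iodo-4,5,6-trimethoxyphenol | Oc1c(I)c(OCc2ccccc2)c(OC)c(OC)c1OC
A5 | alternative 2 | 1-(benzyloxy)-4-ethynylbenzene | C#Cc1ccc(OCc2ccccc2)cc1
A6 | alternative 2 | 5-(benzyloxy)-2-[4-(benzyloxy)phenyl]-6,7,8-trimethoxy-4H-chromen-4-one | COc1c(OC)c(OCc2ccccc2)c2c(=O)cc(-c3ccc(OCc4ccccc4)cc3)oc2c1OC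
A7 | alternative 3 | kaempferol (3,5,7-trihydroxy-2-(4-hydroxyphenyl)-4H-chromen-4-one) | O=c1c(O)c(-c2ccc(O)cc2)oc2cc(O)cc(O)c12
A8 | alternative 3 | 3-(benzyloxy)-2-[4-(benzyloxy)phenyl]-6,8-dibromo-5-hydroxy-7-methoxy-4H-chromen-4-one | COc1c(Br)c(O)c2c(=O)c(OCc3ccccc3)c(-c3ccc(OCc4ccccc4)cc3)oc2c1Br
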